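**Retrosynthetic overview**
- Lepidine C ⇒ both imidazole rings opened to a bis(methyl imidate) plus two molecules of aminoacetaldehyde dimethyl acetal; the bis-imidate comes from a bis(arylacetonitrile) by a Pinner reaction.
- Bis(arylacetonitrile) ⇒ bis(2-nitroethyl) diaryl ether (nitro → aldoxime → nitrile), so each nitro-bearing carbon becomes C2 of an imidazole.
- Key C–C disconnection: both ArCH2–C bonds, made by a twofold Henry (nitro-aldol) condensation of a diaryl ether dialdehyde with two molecules of nitromethane, then C=C reduction; the dialdehyde comes from SNAr of 2-fluoro-5-methoxybenzaldehyde with 3-hydroxybenzaldehyde.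
- Ring order: both benzene rings are bought (ring A methoxylated, ring B plain); the two imidazole rings are formed last, together, in one operation.

Assumption: Lepidine C has no stereocentre or stereogenic axis, so "single enantiomer" reduces to the constitution shown and no asymmetric step is needed.

Bookkeeping: steps 2, 6 and 7 act on both side chains at once. Each entry on a Reactants or "Reagents that add atoms" line stands for one molecule, so a partner that is taken up twice is entered twice. Nitromethane 4 in step 2 and acetal 13 in step 7 appear once as reactant and once as reagent; methanol and HCl in step 6 appear twice as reagents.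

**Route**

Step 1
Reactants: 1 2-fluoro-5-methoxybenzaldehyde; 2 3-hydroxybenzaldehyde
Product: 3 2-(3-formylphenoxy)-5-methoxybenzaldehyde
Conditions: K2CO3 (1.5 equiv), DMAc, 130 °C, 12 h
Reagents that add atoms: none
Why: SNAr (addition–elimination) in which the ortho-formyl group activates the C–F bond of 1 toward the phenoxide of 2 and fluoride is the best leaving group for this mechanism.

Step 2
Reactants: 3 2-(3-formylphenoxy)-5-methoxybenzaldehyde; 4 nitromethane
Product: 6 4-methoxy-2-[(E)-2-nitroethenyl]-1-{3-[(E)-2-nitroethenyl]phenoxy}benzene, via bis(nitro alcohol) 5 (not isolated)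
Conditions: 4 (10 equiv), NH4OAc (0.5 equiv), AcOH, 100 °C, 4 h
Reagents that add atoms: nitromethane C[N+](=O)[O-]
Why: Twofold Henry (nitro-aldol) condensation in which one nitronate of 4 adds to each of the two aldehydes of 3 (two molecules of 4 in all), making the C–C bonds that later link each CH2 to imidazole C2, and the β-nitro alcohol 5 dehydrates under the NH4OAc/AcOH conditions to the thermodynamically favoured E-nitroalkene.

Step 3
Reactants: 6 4-methoxy-2-[(E)-2-nitroethenyl]-1-{3-[(E)-2-nitroethenyl]phenoxy}benzene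
Product: 7 4-methoxy-2-(2-nitroethyl)-1-[3-(2-nitroethyl)phenoxy]benzene
Conditions: NaBH4 (4 equiv), SiO2, CHCl3/i-PrOH (4:1), rt, 1 h; AcOH quench
Reagents that add atoms: none
Why: Conjugate (1,4) hydride reduction of both nitroalkenes, with SiO2 protonating the nitronate quickly so that Michael dimerisation onto unreacted nitroalkene is suppressed; nothing else in 6 is reduced by NaBH4.

Step 4
Reactants: 7 4-methoxy-2-(2-nitroethyl)-1-[3-(2-nitroethyl)phenoxy]benzene
Product: 9 2-{2-[3-(2-(hydroxyimino)ethyl)phenoxy]-5-methoxyphenyl}acetaldehyde oxime (E/Z mixture at both C=N), via bis(O-benzyl nitronate) 8 (not isolated)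
Conditions: BnBr (2.2 equiv), KOH (2.1 equiv), n-Bu4NI (10 mol %), THF, rt, 3 h
Reagents that add atoms: none
Why: O-benzylation of each potassium nitronate gives nitronic ester 8, which fragments in a Hass–Bender-type redox step to the aldoxime and benzaldehyde; the oxime geometry does not matter because the C=N becomes C≡N in the next step.

Step 5
Reactants: 9 2-{2-[3-(2-(hydroxyimino)ethyl)phenoxy]-5-methoxyphenyl}acetaldehyde oxime
Product: 11 2-{2-[3-(cyanomethyl)phenoxy]-5-methoxyphenyl}acetonitrile, via bis(O-acetyl oxime) 10 (not isolated)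
Conditions: Ac2O (solvent), NaOAc (0.2 equiv), 110 °C, 2 h
Reagents that add atoms: none
Why: Aldoxime dehydration in which O-acetylation turns each hydroxyl into an acetate leaving group and β-elimination from 10 gives the nitrile, both oxime isomers converging on the same product.

Step 6
Reactants: 11 2-{2-[3-(cyanomethyl)phenoxy]-5-methoxyphenyl}acetonitrile
Product: 12 methyl 2-{2-[3-(2-imino-2-methoxyethyl)phenoxy]-5-methoxyphenyl}ethanimidate dihydrochloride
Conditions: HCl (g, to saturation), MeOH (6 equiv), CH2Cl2, 0 °C → 4 °C, 24 h; evaporate cold, use crude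
Reagents that add atoms: methanol CO; methanol CO; hydrogen chloride Cl; hydrogen chloride Cl
Why: Pinner reaction in which anhydrous HCl activates each nitrile toward addition of one methanol and each imidate is held as its stable hydrochloride in the cold, the aryl ethers being inert.

Step 7
Reactants: 12 methyl 2-{2-[3-(2-imino-2-methoxyethyl)phenoxy]-5-methoxyphenyl}ethanimidate dihydrochloride; 13 2,2-dimethoxyethanamine (aminoacetaldehyde dimethyl acetal)
Product: 15 Lepidine C, via bis-amidine dihydrochloride 14 (not isolated)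
Conditions: 13 (2.4 equiv), MeOH, rt, 16 h; evaporate; 6 M aq HCl, 80 °C, 2 h; aq NaOH to pH 10
Reagents that add atoms: 2,2-dimethoxyethanamine NCC(OC)OC
Why: Amine–imidate exchange on each arm (two molecules of 13 in all) gives the N-(2,2-dimethoxyethyl)amidine, and on acid unmasking of the acetal the second amidine nitrogen closes onto the oxocarbenium carbon and loss of methanol aromatises the ring (amidine–aminoacetal imidazole annulation), forming both imidazoles in one pot.

**Compound list**

1 | 2-fluoro-5-methoxybenzaldehyde | COc1ccc(F)c(C=O)c1 | starting material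
2 | 3-hydroxybenzaldehyde | O=Cc1cccc(O)c1 | starting material
3 | 2-(3-formylphenoxy)-5-methoxybenzaldehyde | COc1ccc(Oc2cccc(C=O)c2)c(C=O)c1 | intermediate
4 | nitromethane | C[N+](=O)[O-] | starting material
5 | 1-{2-[3-(1-hydroxy-2-nitroethyl)phenoxy]-5-methoxyphenyl}-2-nitroethanol (bis(nitro alcohol), mixture of racemic diastereomers; both carbinol centres are destroyed on dehydration) | COc1ccc(Oc2cccc(C(O)C[N+](=O)[O-])c2)c(C(O)C[N+](=O)[O-])c1 | intermediate (not isolated)
6 | 4-methoxy-2-[(E)-2-nitroethenyl]-1-{3-[(E)-2-nitroethenyl]phenoxy}benzene | COc1ccc(Oc2cccc(/C=C/[N+](=O)[O-])c2)c(/C=C/[N+](=O)[O-])c1 | intermediate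
7 | 4-methoxy-2-(2-nitroethyl)-1-[3-(2-nitroethyl)phenoxy]benzene | COc1ccc(Oc2cccc(CC[N+](=O)[O-])c2)c(CC[N+](=O)[O-])c1 | intermediate
8 | bis(O-benzyl nitronate) of 7 (benzyl nitronic ester on both side chains, C=N isomer mixture) | COc1ccc(Oc2cccc(CC=[N+]([O-])OCc3ccccc3)c2)c(CC=[N+]([O-])OCc2ccccc2)c1 | intermediate (not isolated)
9 | 2-{2-[3-(2-(hydroxyimino)ethyl)phenoxy]-5-methoxyphenyl}acetaldehyde oxime (bis-aldoxime, E/Z mixture at both C=N, used as such) | COc1ccc(Oc2cccc(CC=NO)c2)c(CC=NO)c1 | intermediate
10 | bis(O-acetyl oxime) of 9 (C=N isomer mixture) | COc1ccc(Oc2cccc(CC=NOC(C)=O)c2)c(CC=NOC(C)=O)c1 | intermediate (not isolated)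
11 | 2-{2-[3-(cyanomethyl)phenoxy]-5-methoxyphenyl}acetonitrile | COc1ccc(Oc2cccc(CC#N)c2)c(CC#N)c1 | intermediate
12 | methyl 2-{2-[3-(2-imino-2-methoxyethyl)phenoxy]-5-methoxyphenyl}ethanimidate dihydrochloride | COc1ccc(Oc2cccc(CC(=N)OC)c2)c(CC(=N)OC)c1.Cl.Cl | intermediate
13 | 2,2-dimethoxyethanamine (aminoacetaldehyde dimethyl acetal) | NCC(OC)OC | starting material
14 | N-(2,2-dimethoxyethyl)-2-{2-[3-(2-[(2,2-dimethoxyethyl)amino]-2-iminoethyl)phenoxy]-5-methoxyphenyl}ethanimidamide dihydrochloride | COc1ccc(Oc2cccc(CC(=N)NCC(OC)OC)c2)c(CC(=N)NCC(OC)OC)c1.Cl.Cl | intermediate (not isolated)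
15 | Lepidine C, 2-{2-[3-(1H-imidazol-2-ylmethyl)phenoxy]-5-methoxybenzyl}-1H-imidazole (achiral) | COc1ccc(Oc2cccc(Cc3ncc[nH]3)c2)c(Cc2ncc[nH]2)c1 | target

**Step count and risks**

Total steps: 7. Longest linear sequence: 7 steps (1 or 2 → 15).

Three steps most likely to fail:

Step 3 (NaBH4 reduction of the bis-nitroalkene). The nitronate formed can add in Michael fashion to unreacted nitroalkene, and with two nitrovinyl arms this gives oligomers. The fallback sets out from 3 and comes back at 7. The nitro-aldol is run as a plain addition (4 as solvent, catalytic Et3N, rt) and the bis(nitro alcohol) 5 is isolated. It is acetylated (Ac2O, catalytic H2SO4, 0 °C → rt) to 1-{2-[3-(1-acetoxy-2-nitroethyl)phenoxy]-5-methoxyphenyl}-2-nitroethyl acetate F1. Treatment of F1 with NaBH4 in EtOH at 0 °C gives 7. The nitroalkene is released slowly by loss of acetate and reduced at once, so it never accumulates.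

Step 4 (nitro → aldoxime by O-benzylation and fragmentation). On a bis-nitronate the liberated benzaldehyde can re-add (Henry), or the oxime can be over-benzylated. The fallback sets out from 7 and comes back at 11, by-passing 9. Nitrosative oxidation of both primary nitro groups (NaNO2, AcOH, DMSO, 35 °C; nitrolic acid pathway) gives 2-{2-[3-(carboxymethyl)phenoxy]-5-methoxyphenyl}acetic acid F2. Activation with 1,1'-carbonyldiimidazole in THF gives the bis(acyl imidazolide) 1-(1H-imidazol-1-yl)-2-{2-[3-(2-(1H-imidazol-1-yl)-2-oxoethyl)phenoxy]-5-methoxyphenyl}ethanone F3, which is not isolated. Aqueous NH3 converts it into 2-{2-[3-(2-amino-2-oxoethyl)phenoxy]-5-methoxyphenyl}acetamide F4. Dehydration (trifluoroacetic anhydride, pyridine, CH2Cl2, 0 °C) delivers the bis-nitrile 11.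

Step 7 (double amidine formation and acid cyclisation). Imidate hydrolysis to ester or amide, or incomplete closure of one of the two rings, would give hard-to-separate polar mixtures. The fallback sets out from 12 and comes back at 15. Condensation of 12 with ethylenediamine (MeOH, 0 °C → reflux, then aq NaOH) gives 2-{2-[3-(4,5-dihydro-1H-imidazol-2-ylmethyl)phenoxy]-5-methoxybenzyl}-4,5-dihydro-1H-imidazole F5, a robust tolazoline-type imidazoline synthesis. F5 is then dehydrogenated over 10 % Pd/C in refluxing xylene to 15. Because no oxidant is present, the doubly activated benzylic CH2 groups are not attacked.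

**Further compounds**

F1 | step 3 | 1-{2-[3-(1-acetoxy-2-nitroethyl)phenoxy]-5-methoxyphenyl}-2-nitroethyl acetate (diastereomer mixture) | COc1ccc(Oc2cccc(C(OC(C)=O)C[N+](=O)[O-])c2)c(C(OC(C)=O)C[N+](=O)[O-])c1
F2 | step 4 | 2-{2-[3-(carboxymethyl)phenoxy]-5-methoxyphenyl}acetic acid | COc1ccc(Oc2cccc(CC(=O)O)c2)c(CC(=O)O)c1
F3 | step 4 | 1-(1H-imidazol-1-yl)-2-{2-[3-(2-(1H-imidazol-1-yl)-2-oxoethyl)phenoxy]-5-methoxyphenyl}ethanone (bis(acyl imidazolide), not isolated) | COc1ccc(Oc2cccc(CC(=O)n3ccnc3)c2)c(CC(=O)n2ccnc2)c1
F4 | step 4 | 2-{2-[3-(2-amino-2-oxoethyl)phenoxy]-5-methoxyphenyl}acetamide | COc1ccc(Oc2cccc(CC(N)=O)c2)c(CC(N)=O)c1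
F5 | step 7 | 2-{2-[3-(4,5-dihydro-1H-imidazol-2-ylmethyl)phenoxy]-5-methoxybenzyl}-4,5-dihydro-1H-imidazole | COc1ccc(Oc2cccc(CC3=NCCN3)c2)c(CC2=NCCN2)c1
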